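You want the mono adduct in the flask at 6.0 d, so the next decision is how much reagent to charge. The highest reading doesn't answer that: the dusk run reaches 42% and the winter run 38%, yet at 6.00 d they read 39% and 12%.

| flask | substrate | reagent | remark | time |
|---|---|---|---|---|
| dusk | 0.55 M | 0.86 M | run made earlier |  |
| autumn | 0.55 M | 1.1 M | run made earlier |  |
| winter | 0.55 M | 1.4 M | run made earlier |  |
| Monday's | 0.55 M | 0.825 M |  | 6.0 d |
| Thursday's | 0.55 M | 1.38 M |  | 6.0 d |
| Friday's | 0.55 M | 1.65 M |  | 6.0 d |

| run | time / d | mono adduct / % | double product / % |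
|---|---|---|---|
| dusk | 0.500 | 37 | 14 |
| dusk | 1.67 | 39 | 17 |
| dusk | 3.00 | 42 | 12 |
| dusk | 4.00 | 42 | 10 |
| dusk | 6.00 | 39 | 7 |
| autumn | 1.25 | 39 | 26 |
| autumn | 2.50 | 36 | 15 |
| autumn | 4.00 | 34 | 13 |
| autumn | 5.00 | 31 | 9 |
| autumn | 6.00 | 28 | 5 |
| winter | 0.500 | 38 | 29 |
| winter | 0.833 | 38 | 33 |
| winter | 1.67 | 34 | 30 |
| winter | 3.00 | 25 | 19 |
| winter | 6.00 | 12 | 10 |

(standard deviation of a reading: 1.5 percentage points)

- the earlier runs were read with a standard deviation of 1.5 percentage points

- final mono adduct, as a percentage of the substrate charged, for each flask in turn (Monday's, Thursday's, Friday's)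

So work with the fraction left, not the amount made. Take the mono adduct at 6.00 d over that at 3.00 d:

dusk: 39% / 42% = 0.929

winter: 12% / 25% = 0.480

Call this fraction the keep. Multiplying by it treats the late loss as pseudo-first-order, and each keep is a reading, since every reading behind it carries 1.5 points. The winter run keeps less than the dusk run at 1.63 times the reagent charge.

My reckoning follows from that. Monday's, at 0.825 M, sits just below the dusk charge of 0.86 M, so I put it near 39%. Thursday's, at 1.38 M, sits just below the winter charge, so I take the winter stock at 3.00 d and the winter keep: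

25% × 0.480 = 12.0%

Friday's, charged above the winter run, should end lower still. The decision is to charge low, at Monday's 0.825 M.

The forecast reads 41%, 13% and 5%, higher than my 39% for Monday's and my 12.0% for Thursday's, on this ground: “Its late decay therefore tracks how much reagent survives the fast early stages”.

Monday's gives 42.2%, Thursday's 15.3% against my 12.0%, and Friday's 8.28%.

    substrate + reagent → mono adduct + by-product (k = 2.90 × 10⁻⁵ M⁻¹ s⁻¹)
    reagent ⇌ dormant form (K = 0.360, k = 2.80 × 10⁻⁶ s⁻¹)
    double product → over-reaction product (k = 7.80 × 10⁻⁶ s⁻¹)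
    reagent + mono adduct ⇌ double product + by-product (K = 2.80, k = 3.00 × 10⁻⁵ M⁻¹ s⁻¹)

The low charge stands: Monday's ends with 5.3% of its reagent charge left, Thursday's with 19%. Put the winter keep of 0.480 on Thursday's 27.1% at 3.00 d and you get 13.0%, against the 15.3% found. On Friday's 19.5% at 3.00 d it gives 9.36%, and Friday's flask holds 8.28% at 6.00 d.

(The runs come from a simulation with made-up constants; noise was put on by code.)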